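**Retrosynthetic overview**
1. Last bond: Suzuki–Miyaura union of an α‑bromo‑γ‑ylidenebutenolide (carrying the polyene and ring A) with the (E)‑alkenyl boronate of the epoxide end group.
2. Butenolide (last ring formed): tandem Sonogashira/5‑exo‑dig lactonisation of (E)‑2,3‑dibromoacrylic acid with a terminal polyenyne. The polyenyne comes from a symmetric C14 tetraene‑diyne (double Wittig on glyoxal) mono‑coupled to the actinol‑derived enol triflate; the ring A carbocycle is bought, not built.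
3. Epoxide end group (first rings formed, both at once): the cyclohexane and the oxirane are closed in one intramolecular Darzens epoxy‑annulation of an acyclic α‑chloro ester/methyl ketone; the silyloxy stereocentre controls both new centres.
4. Acyclic precursor: methyl 3,3‑dimethylpent‑4‑enoate by α‑chlorination, aldehyde‑selective Wacker oxidation, Keck methallylation and ozonolysis.

Assumption: (4R,6R)‑actinol and (E)‑3‑methylpent‑2‑en‑4‑yn‑1‑ol are bought as single isomers (industrial carotenoid/vitamin A building blocks).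
Assumption: species of catalytic cycles and metal adducts that are only hydrolysed on work‑up are not numbered.

**Step 1**
Reactants: 1 methyl 3,3‑dimethylpent‑4‑enoate
Product: 3 methyl 2‑chloro‑3,3‑dimethylpent‑4‑enoate (racemic), via lithium ester enolate 2 (not isolated)
Conditions: LiN(iPr)2 (1.1 equiv), THF, −78 °C; enolate cannulated into C2Cl6 (1.2 equiv), THF, −78 → −40 °C
Reagents that add atoms: lithium diisopropylamide, [Li]N(C(C)C)C(C)C (lithium of 2); hexachloroethane, ClC(Cl)(Cl)C(Cl)(Cl)Cl (chlorine of 3)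
Why: Electrophilic α‑chlorination of the ester lithium enolate by positive‑chlorine transfer from C2Cl6, with inverse addition to avoid dichlorination; the new C2 centre is racemic and is erased in step 6.

**Step 2**
Reactants: 3 methyl 2‑chloro‑3,3‑dimethylpent‑4‑enoate
Product: 4 methyl 2‑chloro‑3,3‑dimethyl‑5‑oxopentanoate (racemic)
Conditions: PdCl2(PhCN)2 (12 mol%), CuCl2·2H2O (12 mol%), AgNO2 (6 mol%), O2 (1 atm), tBuOH/MeNO2 15:1, 25 °C
Reagents that add atoms: dioxygen, O=O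
Why: Nitrite‑modified aldehyde‑selective (anti‑Markovnikov) Wacker oxidation; the quaternary allylic carbon steers oxygen to the terminal carbon and the α‑chloro ester is inert.

**Step 3**
Reactants: 4 methyl 2‑chloro‑3,3‑dimethyl‑5‑oxopentanoate; 5 tributyl(2‑methylallyl)stannane
Product: 6 methyl (5R)‑2‑chloro‑5‑hydroxy‑3,3,7‑trimethyloct‑7‑enoate (both C2 epimers)
Conditions: (R)‑BINOL (20 mol%), Ti(OiPr)4 (10 mol%), 4 Å sieves, CH2Cl2, −20 °C, 48 h; aq. NaHCO3; crude used at once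
Reagents that add atoms: none
Why: Keck catalytic asymmetric allylation: the (R)‑BINOL/Ti Lewis acid delivers the methallyl group to the Re face of the unbranched aldehyde (same sense as (R)‑BINOL giving (R)‑1‑phenylbut‑3‑en‑1‑ol), setting C5 as R; the methallyl group is a masked acetonyl unit.

**Step 4**
Reactants: 6 methyl (5R)‑2‑chloro‑5‑hydroxy‑3,3,7‑trimethyloct‑7‑enoate
Product: 7 methyl (5R)‑2‑chloro‑3,3,7‑trimethyl‑5‑[(triethylsilyl)oxy]oct‑7‑enoate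
Conditions: Et3SiCl (1.2 equiv), imidazole (2 equiv), CH2Cl2, 0 → 25 °C
Reagents that add atoms: chlorotriethylsilane, CC[Si](Cl)(CC)CC
Why: Standard imidazole‑promoted silylation, done immediately so the δ‑hydroxy ester cannot lactonise; the TES ether blocks retro‑aldol chemistry in step 6.

**Step 5**
Reactants: 7 methyl (5R)‑2‑chloro‑3,3,7‑trimethyl‑5‑[(triethylsilyl)oxy]oct‑7‑enoate
Product: 8 methyl (5S)‑2‑chloro‑3,3‑dimethyl‑7‑oxo‑5‑[(triethylsilyl)oxy]octanoate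
Conditions: O3, CH2Cl2, NaHCO3, −78 °C; then Me2S, −78 → 25 °C
Reagents that add atoms: ozone, [O-][O+]=O
Why: Ozonolysis of the 1,1‑disubstituted alkene with reductive work‑up unmasks the methyl ketone; C5 is untouched (R becomes S only through CIP priorities).

**Step 6 (key step)**
Reactants: 8 methyl (5S)‑2‑chloro‑3,3‑dimethyl‑7‑oxo‑5‑[(triethylsilyl)oxy]octanoate
Product: 11 methyl (1S,4S,6R)‑4‑hydroxy‑2,2,6‑trimethyl‑7‑oxabicyclo[4.1.0]heptane‑1‑carboxylate, via potassium chlorohydrin alkoxide 9 (not isolated), via silyl epoxy ester 10 (not isolated)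
Conditions: tBuOK (1.2 equiv, slow addition), THF (0.02 M), −40 → 0 °C; then AcOH (1.5 equiv), Bu4NF (1.5 equiv), 0 → 20 °C
Reagents that add atoms: potassium tert‑butoxide, CC(C)(C)[O-].[K+] (potassium of 9)
Why: Proposed new method: an intramolecular Darzens glycidic‑ester condensation in which the α‑chloro ester enolate adds 6‑exo to the methyl ketone through a chair with the silyloxy group and the ketone methyl equatorial (no 1,3‑diaxial clash with the gem‑dimethyl group), and only the aldolate with axial O(−) anti‑periplanar to axial C–Cl closes by 3‑exo‑tet SN2, so the reversible aldol funnels material to the oxirane anti to the silyl ether (C1 S, C6 R from C4 S); the closest known reactions are the intermolecular Darzens condensation of α‑chloro esters with ketones and base‑mediated aldol/SN2 epoxy‑annulations, and fluoride then removes the TES group in the same flask.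

**Step 7**
Reactants: 11 methyl (1S,4S,6R)‑4‑hydroxy‑2,2,6‑trimethyl‑7‑oxabicyclo[4.1.0]heptane‑1‑carboxylate
Product: 12 (1S,4S,6R)‑4‑hydroxy‑2,2,6‑trimethyl‑7‑oxabicyclo[4.1.0]heptane‑1‑carbaldehyde
Conditions: iBu2AlH (2.3 equiv), CH2Cl2, −78 °C, 1 h; MeOH, aq. potassium sodium tartrate
Reagents that add atoms: none
Why: Partial reduction of the ester with iBu2AlH at −78 °C (the aluminium hemiacetal next to the oxirane oxygen collapses only on work‑up); one extra equivalent is consumed by the free hydroxyl.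

**Step 8**
Reactants: 12 (1S,4S,6R)‑4‑hydroxy‑2,2,6‑trimethyl‑7‑oxabicyclo[4.1.0]heptane‑1‑carbaldehyde
Product: 13 (1S,4S,6R)‑2,2,6‑trimethyl‑1‑[(E)‑2‑(4,4,5,5‑tetramethyl‑1,3,2‑dioxaborolan‑2‑yl)ethenyl]‑7‑oxabicyclo[4.1.0]heptan‑4‑ol
Conditions: CrCl2 (8 equiv), Cl2CHBpin (2 equiv), LiI (4 equiv), THF, 25 °C
Reagents that add atoms: 2‑(dichloromethyl)‑4,4,5,5‑tetramethyl‑1,3,2‑dioxaborolane, CC1(C)OB(C(Cl)Cl)OC1(C)C
Why: Takai–Utimoto boryl‑olefination: the geminal dichromium reagent adds to the non‑enolisable aldehyde and anti‑eliminates to the (E)‑alkenyl boronate; hydroxyl and oxirane tolerate divalent chromium.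

**Step 9**
Reactants: 14 (2E)‑3‑methylpent‑2‑en‑4‑yn‑1‑ol
Product: 16 [(2E)‑3‑methylpent‑2‑en‑4‑yn‑1‑yl]triphenylphosphonium bromide, via allylic bromide 15 (not isolated)
Conditions: PBr3 (0.4 equiv), Et2O, −10 °C; washed ether solution then PPh3 (1.05 equiv), toluene, 25 °C, 16 h
Reagents that add atoms: phosphorus tribromide, BrP(Br)Br; triphenylphosphine, c1ccc(cc1)P(c1ccccc1)c1ccccc1
Why: SN2 bromination of the primary allylic alcohol keeps the E geometry, and the allylic bromide quaternises PPh3 (Wittig salt formation).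

**Step 10**
Reactants: 16 [(2E)‑3‑methylpent‑2‑en‑4‑yn‑1‑yl]triphenylphosphonium bromide (2.05 equiv); 17 glyoxal (as commercial trimer dihydrate)
Product: 20 (3E,5E,7E,9E)‑3,10‑dimethyldodeca‑3,5,7,9‑tetraene‑1,11‑diyne, via phosphonium ylide 18 (not isolated), via dienynal 19 (not isolated)
Conditions: LiOEt (2.1 equiv), EtOH/DMF, 0 → 25 °C; then I2 (2 mol%), CH2Cl2, diffuse light, 25 °C
Reagents that add atoms: none
Why: Two‑fold Wittig olefination of glyoxal with the semi‑stabilised allylic ylide, followed by iodine‑catalysed equilibration of the two new disubstituted double bonds to the thermodynamic all‑E tetraene.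

**Step 11**
Reactants: 21 (4R,6R)‑4‑hydroxy‑2,2,6‑trimethylcyclohexan‑1‑one (actinol)
Product: 22 (1R,5R)‑3,3,5‑trimethyl‑4‑oxocyclohexyl acetate
Conditions: Ac2O (1.5 equiv), pyridine, DMAP (5 mol%), CH2Cl2, 25 °C
Reagents that add atoms: acetic anhydride, CC(=O)OC(C)=O
Why: DMAP‑catalysed acetylation of the secondary alcohol installs the acetate of ring A at the outset; the carbinol centre is untouched.

**Step 12**
Reactants: 22 (1R,5R)‑3,3,5‑trimethyl‑4‑oxocyclohexyl acetate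
Product: 23 (4R)‑4‑acetoxy‑2,6,6‑trimethylcyclohex‑1‑en‑1‑yl trifluoromethanesulfonate
Conditions: Tf2O (1.3 equiv), 2,6‑di‑tert‑butyl‑4‑methylpyridine (1.5 equiv), CH2Cl2, 0 → 25 °C
Reagents that add atoms: trifluoromethanesulfonic anhydride, O=S(=O)(OS(=O)(=O)C(F)(F)F)C(F)(F)F
Why: O‑triflation of the ketone with a hindered pyridine base; only one α‑carbon bears hydrogen, so a single tetrasubstituted enol triflate forms (that methyl stereocentre is deliberately destroyed, the acetoxy centre stays R).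

**Step 13**
Reactants: 23 (4R)‑4‑acetoxy‑2,6,6‑trimethylcyclohex‑1‑en‑1‑yl trifluoromethanesulfonate; 20 (3E,5E,7E,9E)‑3,10‑dimethyldodeca‑3,5,7,9‑tetraene‑1,11‑diyne (3 equiv)
Product: 24 (1R)‑4‑[(3E,5E,7E,9E)‑3,10‑dimethyldodeca‑3,5,7,9‑tetraene‑1,11‑diyn‑1‑yl]‑3,5,5‑trimethylcyclohex‑3‑en‑1‑yl acetate
Conditions: Pd(PPh3)4 (5 mol%), CuI (10 mol%), iPr2NH (3 equiv), DMF, 25 → 40 °C, degassed, dark
Reagents that add atoms: none
Why: Sonogashira coupling of the enol triflate with one terminus of the symmetric diyne; excess hydrocarbon diyne suppresses double coupling and is recovered by chromatography (hydrocarbon versus mono‑acetate).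

**Step 14**
Reactants: 25 propiolic acid
Product: 26 (2E)‑2,3‑dibromoprop‑2‑enoic acid
Conditions: Br2 (1.0 equiv), CHCl3, 0 → 25 °C, dark
Reagents that add atoms: bromine, BrBr
Why: Ionic anti‑addition of bromine to the alkyne gives the E (trans) dibromide, whose β‑bromine is cis to CO2H as lactonisation requires.

**Step 15**
Reactants: 24 (1R)‑4‑[(3E,5E,7E,9E)‑3,10‑dimethyldodeca‑3,5,7,9‑tetraene‑1,11‑diyn‑1‑yl]‑3,5,5‑trimethylcyclohex‑3‑en‑1‑yl acetate; 26 (2E)‑2,3‑dibromoprop‑2‑enoic acid (1.3 equiv)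
Product: 28 (1R)‑4‑{(3E,5E,7E,9E,11Z)‑11‑[4‑bromo‑5‑oxofuran‑2(5H)‑ylidene]‑3,10‑dimethylundeca‑3,5,7,9‑tetraen‑1‑yn‑1‑yl}‑3,5,5‑trimethylcyclohex‑3‑en‑1‑yl acetate, via bromo enynoic acid 27 (not isolated)
Conditions: PdCl2(PPh3)2 (5 mol%), CuI (10 mol%), Et3N (5 equiv), MeCN/THF 1:1, 25 °C, degassed, dark
Reagents that add atoms: none
Why: Tandem Sonogashira coupling/5‑exo‑dig oxacyclisation: zerovalent palladium inserts selectively into the more electrophilic β‑C–Br bond, and the cis carboxylate then adds anti across the alkyne to give the (Z)‑γ‑ylidene‑α‑bromobutenolide.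

**Step 16**
Reactants: 28 the bromobutenolide of step 15; 13 (1S,4S,6R)‑2,2,6‑trimethyl‑1‑[(E)‑2‑(4,4,5,5‑tetramethyl‑1,3,2‑dioxaborolan‑2‑yl)ethenyl]‑7‑oxabicyclo[4.1.0]heptan‑4‑ol (1.3 equiv)
Product: 29 pyrrhoxanthin (target CNP0337675.1)
Conditions: Pd(dppf)Cl2 (dppf = 1,1'‑bis(diphenylphosphino)ferrocene; 10 mol%), CsF (3 equiv), THF/H2O 10:1, 40 °C, degassed, dark
Reagents that add atoms: none
Why: Suzuki–Miyaura coupling of the α‑bromobutenolide with the (E)‑alkenyl boronate under fluoride activation, mild enough for the acetate, the enol lactone and the vinyl oxirane; both alkene geometries are retained and no stereocentre is touched.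

**Compound list**
1 | methyl 3,3‑dimethylpent‑4‑enoate | COC(=O)CC(C)(C)C=C | starting material
2 | lithium 1‑methoxy‑3,3‑dimethylpenta‑1,4‑dien‑1‑olate | COC(O[Li])=CC(C)(C)C=C | intermediate (not isolated)
3 | methyl 2‑chloro‑3,3‑dimethylpent‑4‑enoate (racemic) | COC(=O)C(Cl)C(C)(C)C=C | intermediate
4 | methyl 2‑chloro‑3,3‑dimethyl‑5‑oxopentanoate (racemic) | COC(=O)C(Cl)C(C)(C)CC=O | intermediate
5 | tributyl(2‑methylallyl)stannane | CCCC[Sn](CCCC)(CCCC)CC(C)=C | starting material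
6 | methyl (5R)‑2‑chloro‑5‑hydroxy‑3,3,7‑trimethyloct‑7‑enoate (both C2 epimers) | COC(=O)C(Cl)C(C)(C)C[C@H](O)CC(C)=C | intermediate
7 | methyl (5R)‑2‑chloro‑3,3,7‑trimethyl‑5‑[(triethylsilyl)oxy]oct‑7‑enoate | COC(=O)C(Cl)C(C)(C)C[C@H](O[Si](CC)(CC)CC)CC(C)=C | intermediate
8 | methyl (5S)‑2‑chloro‑3,3‑dimethyl‑7‑oxo‑5‑[(triethylsilyl)oxy]octanoate | COC(=O)C(Cl)C(C)(C)C[C@H](O[Si](CC)(CC)CC)CC(C)=O | intermediate
9 | potassium alkoxide of methyl (1R,2R,4S)‑1‑chloro‑2‑hydroxy‑2,6,6‑trimethyl‑4‑[(triethylsilyl)oxy]cyclohexane‑1‑carboxylate | COC(=O)[C@]1(Cl)[C@](C)([O-])C[C@@H](O[Si](CC)(CC)CC)CC1(C)C.[K+] | intermediate (not isolated)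
10 | methyl (1S,4S,6R)‑2,2,6‑trimethyl‑4‑[(triethylsilyl)oxy]‑7‑oxabicyclo[4.1.0]heptane‑1‑carboxylate | COC(=O)[C@@]12O[C@]1(C)C[C@@H](O[Si](CC)(CC)CC)CC2(C)C | intermediate (not isolated)
11 | methyl (1S,4S,6R)‑4‑hydroxy‑2,2,6‑trimethyl‑7‑oxabicyclo[4.1.0]heptane‑1‑carboxylate | COC(=O)[C@@]12O[C@]1(C)C[C@@H](O)CC2(C)C | intermediate
12 | (1S,4S,6R)‑4‑hydroxy‑2,2,6‑trimethyl‑7‑oxabicyclo[4.1.0]heptane‑1‑carbaldehyde | O=C[C@@]12O[C@]1(C)C[C@@H](O)CC2(C)C | intermediate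
13 | (1S,4S,6R)‑2,2,6‑trimethyl‑1‑[(E)‑2‑(4,4,5,5‑tetramethyl‑1,3,2‑dioxaborolan‑2‑yl)ethenyl]‑7‑oxabicyclo[4.1.0]heptan‑4‑ol | CC1(C)OB(/C=C/[C@@]23O[C@]2(C)C[C@@H](O)CC3(C)C)OC1(C)C | intermediate
14 | (2E)‑3‑methylpent‑2‑en‑4‑yn‑1‑ol | C#C/C(C)=C/CO | starting material
15 | (3E)‑5‑bromo‑3‑methylpent‑3‑en‑1‑yne | C#C/C(C)=C/CBr | intermediate (not isolated)
16 | [(2E)‑3‑methylpent‑2‑en‑4‑yn‑1‑yl]triphenylphosphonium bromide | C#C/C(C)=C/C[P+](c1ccccc1)(c1ccccc1)c1ccccc1.[Br-] | intermediate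
17 | glyoxal | O=CC=O | starting material
18 | [(2E)‑3‑methylpent‑2‑en‑4‑yn‑1‑ylidene]triphenylphosphorane | C#C/C(C)=C/C=P(c1ccccc1)(c1ccccc1)c1ccccc1 | intermediate (not isolated)
19 | (2E,4E)‑5‑methylhepta‑2,4‑dien‑6‑ynal | C#C/C(C)=C/C=C/C=O | intermediate (not isolated)
20 | (3E,5E,7E,9E)‑3,10‑dimethyldodeca‑3,5,7,9‑tetraene‑1,11‑diyne | C#C/C(C)=C/C=C/C=C/C=C(C)/C#C | intermediate
21 | (4R,6R)‑4‑hydroxy‑2,2,6‑trimethylcyclohexan‑1‑one (actinol) | O[C@@H]1C[C@@H](C)C(=O)C(C)(C)C1 | starting material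
22 | (1R,5R)‑3,3,5‑trimethyl‑4‑oxocyclohexyl acetate | CC(=O)O[C@@H]1C[C@@H](C)C(=O)C(C)(C)C1 | intermediate
23 | (4R)‑4‑acetoxy‑2,6,6‑trimethylcyclohex‑1‑en‑1‑yl trifluoromethanesulfonate | CC(=O)O[C@@H]1CC(C)=C(OS(=O)(=O)C(F)(F)F)C(C)(C)C1 | intermediate
24 | (1R)‑4‑[(3E,5E,7E,9E)‑3,10‑dimethyldodeca‑3,5,7,9‑tetraene‑1,11‑diyn‑1‑yl]‑3,5,5‑trimethylcyclohex‑3‑en‑1‑yl acetate | CC(=O)O[C@@H]1CC(C)=C(C#C/C(C)=C/C=C/C=C/C=C(C)/C#C)C(C)(C)C1 | intermediate
25 | propiolic acid | C#CC(=O)O | starting material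
26 | (2E)‑2,3‑dibromoprop‑2‑enoic acid | OC(=O)/C(Br)=C\Br | intermediate
27 | (2E,6E,8E,10E,12E)‑15‑[(4R)‑4‑acetoxy‑2,6,6‑trimethylcyclohex‑1‑en‑1‑yl]‑2‑bromo‑6,13‑dimethylpentadeca‑2,6,8,10,12‑pentaene‑4,14‑diynoic acid | CC(=O)O[C@@H]1CC(C)=C(C#C/C(C)=C/C=C/C=C/C=C(C)/C#C/C=C(/Br)C(=O)O)C(C)(C)C1 | intermediate (not isolated)
28 | (1R)‑4‑{(3E,5E,7E,9E,11Z)‑11‑[4‑bromo‑5‑oxofuran‑2(5H)‑ylidene]‑3,10‑dimethylundeca‑3,5,7,9‑tetraen‑1‑yn‑1‑yl}‑3,5,5‑trimethylcyclohex‑3‑en‑1‑yl acetate | CC(=O)O[C@@H]1CC(C)=C(C#C/C(C)=C/C=C/C=C/C=C(C)/C=C2C=C(Br)C(=O)O/2)C(C)(C)C1 | intermediate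
29 | pyrrhoxanthin: (1R)‑4‑{(3E,5E,7E,9E,11Z)‑11‑[4‑{(E)‑2‑[(1S,4S,6R)‑4‑hydroxy‑2,2,6‑trimethyl‑7‑oxabicyclo[4.1.0]heptan‑1‑yl]ethenyl}‑5‑oxofuran‑2(5H)‑ylidene]‑3,10‑dimethylundeca‑3,5,7,9‑tetraen‑1‑yn‑1‑yl}‑3,5,5‑trimethylcyclohex‑3‑en‑1‑yl acetate | CC(=O)O[C@@H]1CC(C)=C(C#C/C(C)=C/C=C/C=C/C=C(C)/C=C2C=C(/C=C/[C@@]34O[C@]3(C)C[C@@H](O)CC4(C)C)C(=O)O/2)C(C)(C)C1 | target

**Totals**
Total step count: 16. Longest linear sequence: 9 (steps 1–8, then 16).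

**Three steps most likely to fail**

Step 6 (Darzens epoxy‑annulation). Ketone enolisation, Dieckmann‑type acylation, 5‑exo alkylation or loss of silanolate can compete with the desired enolate. Fallback: make the chloro‑enolate by reduction instead of by base. It sets out from 3: a second LiN(iPr)2/C2Cl6 chlorination gives methyl 2,2‑dichloro‑3,3‑dimethylpent‑4‑enoate F1. The same Wacker oxidation, Keck methallylation, silylation and ozonolysis then give in turn methyl 2,2‑dichloro‑3,3‑dimethyl‑5‑oxopentanoate F2, methyl (5R)‑2,2‑dichloro‑5‑hydroxy‑3,3,7‑trimethyloct‑7‑enoate F3, methyl (5R)‑2,2‑dichloro‑3,3,7‑trimethyl‑5‑[(triethylsilyl)oxy]oct‑7‑enoate F4 and methyl (5S)‑2,2‑dichloro‑3,3‑dimethyl‑7‑oxo‑5‑[(triethylsilyl)oxy]octanoate F5. SmI2 (2.2 equiv, THF, −78 °C) removes one chlorine to give a samarium enolate (Reformatsky type, no base, ketone not enolised) that closes onto the ketone to the samarium chlorohydrin alkoxide, methyl (1R,2R,4S)‑1‑chloro‑2‑[(diiodosamario)oxy]‑2,6,6‑trimethyl‑4‑[(triethylsilyl)oxy]cyclohexane‑1‑carboxylate F6. tBuOK added to the same flask (−78 → 0 °C) closes the oxirane, so both rings still form in one operation, and the route is rejoined at 10.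

Step 13 (statistical mono‑coupling of the symmetric diyne 20, which itself depends on the double Wittig of step 10). Fallback: grow the chain linearly from ring A. It sets out from 23: Sonogashira coupling with enynol 14 (Pd(PPh3)4, CuI, iPr2NH) gives (1R)‑4‑[(3E)‑5‑hydroxy‑3‑methylpent‑3‑en‑1‑yn‑1‑yl]‑3,5,5‑trimethylcyclohex‑3‑en‑1‑yl acetate F7. MnO2 in CH2Cl2 oxidises it to (1R)‑3,5,5‑trimethyl‑4‑[(3E)‑3‑methyl‑5‑oxopent‑3‑en‑1‑yn‑1‑yl]cyclohex‑3‑en‑1‑yl acetate F8. Wittig two‑carbon homologation with Ph3P=CHCHO (toluene, 70 °C) gives (1R)‑3,5,5‑trimethyl‑4‑[(3E,5E)‑3‑methyl‑7‑oxohepta‑3,5‑dien‑1‑yn‑1‑yl]cyclohex‑3‑en‑1‑yl acetate F9. Wittig reaction of F9 with ylide 18 (from 16 and NaN(SiMe3)2, THF, −78 °C, which spares the acetate), then I2 equilibration, comes back to the route at 24.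

Step 16 (Suzuki coupling on a base‑sensitive enol lactone with a vinyl oxirane partner). Fallback: base‑free Stille coupling. It sets out from 12: dimethyl (1‑diazo‑2‑oxopropyl)phosphonate with K2CO3 in MeOH gives (1R,4S,6R)‑1‑ethynyl‑2,2,6‑trimethyl‑7‑oxabicyclo[4.1.0]heptan‑4‑ol F10. Hydrostannation (Bu3SnH, PdCl2(PPh3)2, THF, 0 °C) gives (1S,4S,6R)‑2,2,6‑trimethyl‑1‑[(E)‑2‑(tributylstannyl)ethenyl]‑7‑oxabicyclo[4.1.0]heptan‑4‑ol F11. Stille coupling of F11 with 28 (Pd2(dba)3, dba = dibenzylideneacetone, AsPh3, DMF, 25 °C) comes back to the route at 29.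

**Further compounds**
F1 | step 6 | methyl 2,2‑dichloro‑3,3‑dimethylpent‑4‑enoate | COC(=O)C(Cl)(Cl)C(C)(C)C=C
F2 | step 6 | methyl 2,2‑dichloro‑3,3‑dimethyl‑5‑oxopentanoate | COC(=O)C(Cl)(Cl)C(C)(C)CC=O
F3 | step 6 | methyl (5R)‑2,2‑dichloro‑5‑hydroxy‑3,3,7‑trimethyloct‑7‑enoate | COC(=O)C(Cl)(Cl)C(C)(C)C[C@H](O)CC(C)=C
F4 | step 6 | methyl (5R)‑2,2‑dichloro‑3,3,7‑trimethyl‑5‑[(triethylsilyl)oxy]oct‑7‑enoate | COC(=O)C(Cl)(Cl)C(C)(C)C[C@H](O[Si](CC)(CC)CC)CC(C)=C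
F5 | step 6 | methyl (5S)‑2,2‑dichloro‑3,3‑dimethyl‑7‑oxo‑5‑[(triethylsilyl)oxy]octanoate | COC(=O)C(Cl)(Cl)C(C)(C)C[C@H](O[Si](CC)(CC)CC)CC(C)=O
F6 | step 6 | methyl (1R,2R,4S)‑1‑chloro‑2‑[(diiodosamario)oxy]‑2,6,6‑trimethyl‑4‑[(triethylsilyl)oxy]cyclohexane‑1‑carboxylate | COC(=O)[C@]1(Cl)[C@](C)(O[Sm](I)I)C[C@@H](O[Si](CC)(CC)CC)CC1(C)C
F7 | step 13 | (1R)‑4‑[(3E)‑5‑hydroxy‑3‑methylpent‑3‑en‑1‑yn‑1‑yl]‑3,5,5‑trimethylcyclohex‑3‑en‑1‑yl acetate | CC(=O)O[C@@H]1CC(C)=C(C#C/C(C)=C/CO)C(C)(C)C1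
F8 | step 13 | (1R)‑3,5,5‑trimethyl‑4‑[(3E)‑3‑methyl‑5‑oxopent‑3‑en‑1‑yn‑1‑yl]cyclohex‑3‑en‑1‑yl acetate | CC(=O)O[C@@H]1CC(C)=C(C#C/C(C)=C/C=O)C(C)(C)C1
F9 | step 13 | (1R)‑3,5,5‑trimethyl‑4‑[(3E,5E)‑3‑methyl‑7‑oxohepta‑3,5‑dien‑1‑yn‑1‑yl]cyclohex‑3‑en‑1‑yl acetate | CC(=O)O[C@@H]1CC(C)=C(C#C/C(C)=C/C=C/C=O)C(C)(C)C1
F10 | step 16 | (1R,4S,6R)‑1‑ethynyl‑2,2,6‑trimethyl‑7‑oxabicyclo[4.1.0]heptan‑4‑ol | C#C[C@@]12O[C@]1(C)C[C@@H](O)CC2(C)C
F11 | step 16 | (1S,4S,6R)‑2,2,6‑trimethyl‑1‑[(E)‑2‑(tributylstannyl)ethenyl]‑7‑oxabicyclo[4.1.0]heptan‑4‑ol | CCCC[Sn](CCCC)(CCCC)/C=C/[C@@]12O[C@]1(C)C[C@@H](O)CC2(C)C
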